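**Plan**

1. Numbering of the heterobicycle: furo[3,2-b]pyran-5-one (O1, C2-Ph, C3-OH, C3a, O4, C5=O, C6, C7, C7a). The retrosynthesis cuts first the two C–C bonds from C6 and C7 to the bicyclo[2.2.2]octene bridgeheads (retro-[4+2], giving (R)-α-phellandrene and the dihydropyranone 14). It then cuts the lactone bond O4–C3a (giving a Z-enoic acid that carries a C3–C3a epoxide), the C6=C7 alkene (Wittig), the epoxide oxygen, the ring alkene (metathesis) and the benzylic C2–O1 bond (allylic etherification).
2. Forward order: acyclic bis-allyl ether, then the cis-2,5-dihydrofuran, its epoxide, the Z-enoate, the pyranone ring closed onto the oxolane, and the bicyclo[2.2.2]octene last.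
3. Enabling feature: on the oxolane ring O4 (at C3a) and the OH (at C3) are vicinal and trans, O4 is cis to the C7a–C7 bond, and the C2 phenyl is cis to the C7a side chain. This is the pattern left when an epoxide on the free face of a cis-2,5-disubstituted dihydrofuran is opened at C3a, anti, by a carboxyl group held in reach by the Z C6=C7 bond.
4. Stereochemistry: C7a comes from (S)-glycidol and C2 from catalyst control in the iridium step. C3 and C3a come from face-selective epoxidation and the invertive ring closure. The four new bicyclooctene centres come from an endo cycloaddition anti to isopropyl and anti to O1, and the isopropyl centre from (R)-α-phellandrene.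

Key step: step 10

Remark: CIP descriptors of the oxolane carbons change along the route where neighbouring groups change rank, while the spatial arrangement stays that of the SMILES; (R)-(−)-α-phellandrene of high optical purity is assumed.

**Route**

Step 1
Reactants: 1 (S)-glycidol
Product: 2 (2R)-2-{[(4-methoxyphenyl)methoxy]methyl}oxirane
Conditions: NaH, 4-methoxybenzyl chloride, Bu4NI (cat.), THF/DMF, 0 °C → rt
Reagents that add atoms: 4-methoxybenzyl chloride, COc1ccc(CCl)cc1
Why: Williamson etherification of the primary alkoxide, which leaves the stereocentre untouched (the descriptor changes only through CIP ranking).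

Step 2
Reactants: 2 (2R)-2-{[(4-methoxyphenyl)methoxy]methyl}oxirane
Product: 3 (2R)-1-[(4-methoxyphenyl)methoxy]but-3-en-2-ol
Conditions: Me3S+ I− (3 equiv), n-BuLi, THF, −10 °C → rt
Reagents that add atoms: trimethylsulfonium iodide, C[S+](C)C.[I-]
Why: Sulfonium-ylide homologation of a terminal epoxide to an allylic alcohol (attack at the CH2 terminus, then elimination of dimethyl sulfide), which does not touch the carbinol centre.

Step 3
Reactants: 4 (E)-cinnamyl alcohol
Product: 5 tert-butyl (2E)-3-phenylprop-2-en-1-yl carbonate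
Conditions: Boc2O, Bu4NHSO4 (cat.), aq. NaOH, CH2Cl2, 0 °C → rt
Reagents that add atoms: di-tert-butyl dicarbonate, CC(C)(C)OC(=O)OC(=O)OC(C)(C)C
Why: O-acylation of the allylic alcohol under phase-transfer conditions gives the carbonate whose leaving group (tert-butoxide and CO2) does not compete as a nucleophile in step 4.

Step 4
Reactants: 3 (2R)-1-[(4-methoxyphenyl)methoxy]but-3-en-2-ol; 5 tert-butyl (2E)-3-phenylprop-2-en-1-yl carbonate
Product: 7 1-methoxy-4-{[(2R)-2-{[(1S)-1-phenylprop-2-en-1-yl]oxy}but-3-en-1-yl]oxymethyl}benzene, via copper alkoxide 6 (not isolated)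
Conditions: 3 (1.5 equiv), n-BuLi, THF, 0 °C; CuI; then 5, [Ir(cod)Cl]2 (2 mol%), (Sa,Sc,Sc)-O,O′-(1,1′-binaphthalene-2,2′-diyl) N,N-bis(1-phenylethyl)phosphoramidite (4 mol%), THF, rt; aq. NH4Cl
Reagents that add atoms: copper monoiodide, [Cu+].[I-] (copper of intermediate 6 only)
Why: Iridium-catalysed branched-selective allylic etherification with a copper alkoxide, in which the allyl-iridium intermediate is attacked at the benzylic terminus and the ligand enantiomer (chosen to give the S benzylic ether) sets the new centre by catalyst control, while the centre from 3 is carried through.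

Step 5
Reactants: 7 1-methoxy-4-{[(2R)-2-{[(1S)-1-phenylprop-2-en-1-yl]oxy}but-3-en-1-yl]oxymethyl}benzene
Product: 8 (2R,5S)-2-{[(4-methoxyphenyl)methoxy]methyl}-5-phenyl-2,5-dihydrofuran (substituents cis)
Conditions: second-generation Grubbs catalyst (H2IMes)(PCy3)Cl2Ru=CHPh (3 mol%), CH2Cl2, 40 °C
Reagents that add atoms: none
Why: Ring-closing metathesis of two monosubstituted allylic-ether alkenes closes the five-membered ring with loss of ethene, and the two ether centres of 7 translate directly into the cis-2,5 relationship.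

Step 6
Reactants: 8 (2R,5S)-2-{[(4-methoxyphenyl)methoxy]methyl}-5-phenyl-2,5-dihydrofuran
Product: 9 (1S,2S,4R,5R)-2-{[(4-methoxyphenyl)methoxy]methyl}-4-phenyl-3,6-dioxabicyclo[3.1.0]hexane
Conditions: mCPBA (3 equiv), NaHCO3, BHT (cat.), ClCH2CH2Cl, 50 °C
Reagents that add atoms: 3-chloroperoxybenzoic acid, OOC(=O)c1cccc(Cl)c1
Why: Prilezhaev epoxidation of the ring alkene; both substituents sit on one face of the near-planar dihydrofuran, so the peracid should deliver oxygen to the opposite face and thereby fix the two epoxide carbons.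

Step 7
Reactants: 9 (1S,2S,4R,5R)-2-{[(4-methoxyphenyl)methoxy]methyl}-4-phenyl-3,6-dioxabicyclo[3.1.0]hexane
Product: 10 [(1S,2S,4R,5R)-4-phenyl-3,6-dioxabicyclo[3.1.0]hexan-2-yl]methanol
Conditions: DDQ, CH2Cl2/pH 7 buffer (10:1), 0 °C → rt
Reagents that add atoms: none
Why: Oxidative cleavage of the electron-rich 4-methoxybenzyl ether under neutral conditions, which spares the epoxide and the less electron-rich cyclic benzylic ether.

Step 8
Reactants: 10 [(1S,2S,4R,5R)-4-phenyl-3,6-dioxabicyclo[3.1.0]hexan-2-yl]methanol
Product: 11 (1R,2R,4R,5R)-4-phenyl-3,6-dioxabicyclo[3.1.0]hexane-2-carbaldehyde (same spatial arrangement as 10)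
Conditions: Dess–Martin periodinane, NaHCO3, CH2Cl2, 0 °C → rt; crude product used at once
Reagents that add atoms: none
Why: Dess–Martin oxidation of the primary alcohol under buffered, non-basic conditions, which should keep the α-alkoxy aldehyde from epimerising.

Step 9
Reactants: 11 (1R,2R,4R,5R)-4-phenyl-3,6-dioxabicyclo[3.1.0]hexane-2-carbaldehyde
Product: 12 tert-butyl (2Z)-3-[(1S,2S,4R,5R)-4-phenyl-3,6-dioxabicyclo[3.1.0]hexan-2-yl]prop-2-enoate
Conditions: Ph3P=CHCO2t-Bu, MeOH, −20 → 0 °C
Reagents that add atoms: tert-butyl (triphenylphosphoranylidene)acetate, CC(C)(C)OC(=O)C=P(c1ccccc1)(c1ccccc1)c1ccccc1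
Why: Wittig olefination with a stabilised ylide in methanol, conditions under which α-alkoxy aldehydes are known to favour the Z enoate, run without added base so that the aldehyde centre and the epoxide are not endangered.

Step 10
Reactants: 12 tert-butyl (2Z)-3-[(1S,2S,4R,5R)-4-phenyl-3,6-dioxabicyclo[3.1.0]hexan-2-yl]prop-2-enoate
Product: 14 (+)-altholactone [(2R,3R,3aS,7aS)-3-hydroxy-2-phenyl-2,3,3a,7a-tetrahydro-5H-furo[3,2-b]pyran-5-one], via epoxy acid 13 (not isolated)
Conditions: CF3CO2H/CH2Cl2 (1:4), 0 °C → rt; then aq. NaHCO3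
Reagents that add atoms: none
Why: Acid removes the tert-butyl group (E1 loss of 2-methylpropene) and protonates the epoxide, and the carboxyl oxygen of 13 then attacks C1 of the dioxabicyclohexane (the future C3a) from the face opposite the epoxide oxygen, so that the lactone C–O bond forms with inversion while the epoxide oxygen stays on the neighbouring carbon as the free 3-OH. The closest known reaction type is the acid-mediated lactonisation of epoxy acids and epoxy tert-butyl esters by intramolecular epoxide opening. The pyranone ring closes in the 6-exo-tet mode, the breaking C–O bond lying outside the new ring. C3a is set by the backside (SN2-like) trajectory relative to the epoxide installed in step 6, which places O4 cis to the C7a–C7 bond (cis ring fusion), and C3 keeps the configuration of its epoxide C–O bond, trans to O4 and trans to phenyl. The step needs regioselectivity (C3a and not C3) and chemoselectivity (internal carboxyl and not trifluoroacetate): the Z alkene holds the carboxyl over the epoxide carbon next to C7a, attack at the other carbon would demand a bridged seven-membered ring, and trifluoroacetate is too weak a nucleophile to compete with a six-membered intramolecular closure. The conjugated Z alkene is inert to the acid, so the product is directly the dienophile for step 11.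

Step 11
Reactants: 14 (+)-altholactone; 15 (R)-(−)-α-phellandrene [(5R)-2-methyl-5-(propan-2-yl)cyclohexa-1,3-diene]
Product: 16 target, the endo [4+2] adduct (lactone C6 bonded to the bridgehead next to the isopropyl-bearing carbon, lactone C7 bonded to the bridgehead next to the methyl-bearing alkene carbon, lactone ring and isopropyl both syn to the C=C bridge, H-7 trans to H-7a)
Conditions: 15 (10 equiv), BHT (cat.), toluene, 130 °C, sealed tube
Reagents that add atoms: none
Why: Thermal normal-electron-demand Diels–Alder reaction in which the four new centres should follow from the endo rule, from attack on the diene face anti to isopropyl and on the lactone face anti to the C7a–O1 bond (convex face of the cis-fused bicycle), and from the "para" orientation of a 2-methyl diene (the β-carbon C7 bonds to the diene terminus next to the methyl-bearing carbon).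

**Compound list**

1 | (S)-glycidol, (2S)-oxiran-2-ylmethanol | OC[C@H]1CO1 | starting material
2 | (2R)-2-{[(4-methoxyphenyl)methoxy]methyl}oxirane | COc1ccc(COC[C@H]2CO2)cc1 | intermediate
3 | (2R)-1-[(4-methoxyphenyl)methoxy]but-3-en-2-ol | COc1ccc(COC[C@H](O)C=C)cc1 | intermediate
4 | (E)-cinnamyl alcohol, (2E)-3-phenylprop-2-en-1-ol | OC/C=C/c1ccccc1 | starting material
5 | tert-butyl (2E)-3-phenylprop-2-en-1-yl carbonate | CC(C)(C)OC(=O)OC/C=C/c1ccccc1 | intermediate
6 | copper alkoxide of 3 | COc1ccc(COC[C@H](O[Cu])C=C)cc1 | intermediate (not isolated)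
7 | 1-methoxy-4-{[(2R)-2-{[(1S)-1-phenylprop-2-en-1-yl]oxy}but-3-en-1-yl]oxymethyl}benzene | C=C[C@@H](c1ccccc1)O[C@H](C=C)COCc1ccc(OC)cc1 | intermediate
8 | (2R,5S)-2-{[(4-methoxyphenyl)methoxy]methyl}-5-phenyl-2,5-dihydrofuran | C1=C[C@@H](c2ccccc2)O[C@H]1COCc1ccc(OC)cc1 | intermediate
9 | (1S,2S,4R,5R)-2-{[(4-methoxyphenyl)methoxy]methyl}-4-phenyl-3,6-dioxabicyclo[3.1.0]hexane | COc1ccc(COC[C@@H]2O[C@H](c3ccccc3)[C@H]3O[C@@H]23)cc1 | intermediate
10 | [(1S,2S,4R,5R)-4-phenyl-3,6-dioxabicyclo[3.1.0]hexan-2-yl]methanol | OC[C@@H]1O[C@H](c2ccccc2)[C@H]2O[C@@H]12 | intermediate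
11 | (1R,2R,4R,5R)-4-phenyl-3,6-dioxabicyclo[3.1.0]hexane-2-carbaldehyde | O=C[C@@H]1O[C@H](c2ccccc2)[C@H]2O[C@@H]12 | intermediate
12 | tert-butyl (2Z)-3-[(1S,2S,4R,5R)-4-phenyl-3,6-dioxabicyclo[3.1.0]hexan-2-yl]prop-2-enoate | CC(C)(C)OC(=O)/C=C\[C@@H]1O[C@H](c2ccccc2)[C@H]2O[C@@H]12 | intermediate
13 | (2Z)-3-[(1S,2S,4R,5R)-4-phenyl-3,6-dioxabicyclo[3.1.0]hexan-2-yl]prop-2-enoic acid | OC(=O)/C=C\[C@@H]1O[C@H](c2ccccc2)[C@H]2O[C@@H]12 | intermediate (not isolated)
14 | (+)-altholactone, (2R,3R,3aS,7aS)-3-hydroxy-2-phenyl-2,3,3a,7a-tetrahydro-5H-furo[3,2-b]pyran-5-one | O=C1O[C@H]2[C@H](O)[C@@H](c3ccccc3)O[C@H]2C=C1 | intermediate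
15 | (R)-(−)-α-phellandrene, (5R)-2-methyl-5-(propan-2-yl)cyclohexa-1,3-diene | CC1=CC[C@H](C(C)C)C=C1 | starting material
16 | CNP0249919.1, endo adduct of 14 and 15 as described in step 11 | CC1=C[C@@H]2[C@@H]3C(=O)O[C@H]4[C@H](O)[C@@H](c5ccccc5)O[C@H]4[C@@H]3[C@H]1C[C@@H]2C(C)C | target

**Count and risks**

Total step count: 11. Longest linear sequence: 10 (steps 1, 2, 4–11).

Step 11. The lactone alkene is only weakly activated and β-substituted, so the cycloaddition may be slow. On long heating the diene may then isomerise or dimerise, and endo/exo and regiochemical control may erode. Diene of lower optical purity would add a diastereomeric adduct. The fallback sets out from 14 and returns at 16. Compound 14 is silylated (Et3SiOTf, 2,6-lutidine, CH2Cl2, −78 °C) to 3-O-triethylsilyl altholactone F1. The lactone carbonyl of F1 is then activated toward 15 by a Lewis acid (Me2AlCl, CH2Cl2, −40 → 0 °C), which should allow a low temperature and sharpen endo and regiocontrol, to give the O-triethylsilyl adduct F2. HF·pyridine (THF, 0 °C) releases 16.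

Step 6. Oxygen transfer to an alkene deactivated by two allylic C–O bonds may be slow, and prolonged heating with peracid may oxidise the doubly activated benzylic position or cleave the 4-methoxybenzyl ether. The fallback sets out from 8 and returns at 9. OsO4 (cat.) with N-methylmorpholine N-oxide (acetone/H2O) dihydroxylates 8 from the same open face to the cis-diol F3. MeC(OMe)3 with pyridinium tosylate gives the cyclic orthoacetate F4. Acetyl bromide (CH2Cl2, 0 °C) opens F4 through the acetoxonium ion with inversion to the trans bromo acetate F5 and its regioisomer F6. K2CO3 in MeOH removes the acetyl group, and the alkoxide displaces bromide with a second inversion, so F5 and F6 both converge on 9 with the oxygen on the face it had in F3.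

Step 9. Z selectivity may erode with the bulky ester ylide, and the aldehyde may epimerise at its α-carbon or lose the epoxide by β-elimination. The fallback sets out from 11 and returns at 12. CBr4 and PPh3 (Zn dust, CH2Cl2, 0 °C) convert 11 into the 1,1-dibromoalkene F7 (Corey–Fuchs). n-BuLi (2 equiv, THF, −78 °C) followed by Boc2O gives the tert-butyl alkynoate F8. Hydrogen over Lindlar catalyst (Pd/CaCO3 poisoned with Pb(OAc)2, quinoline, EtOAc) gives 12, the Z geometry being fixed by syn delivery of hydrogen.

**Further compounds**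

F1 | step 11 | 3-O-triethylsilyl ether of 14 | O=C1O[C@H]2[C@H](O[Si](CC)(CC)CC)[C@@H](c3ccccc3)O[C@H]2C=C1
F2 | step 11 | O-triethylsilyl ether of 16 | CC1=C[C@@H]2[C@@H]3C(=O)O[C@H]4[C@H](O[Si](CC)(CC)CC)[C@@H](c5ccccc5)O[C@H]4[C@@H]3[C@H]1C[C@@H]2C(C)C
F3 | step 6 | (2S,3R,4S,5R)-2-{[(4-methoxyphenyl)methoxy]methyl}-5-phenyloxolane-3,4-diol | COc1ccc(COC[C@@H]2O[C@H](c3ccccc3)[C@@H](O)[C@H]2O)cc1
F4 | step 6 | cyclic orthoacetate (2-methoxy-2-methyl-1,3-dioxolane) of F3, either epimer at the orthoester carbon | COc1ccc(COC[C@@H]2O[C@H](c3ccccc3)[C@H]3OC(C)(OC)O[C@@H]23)cc1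
F5 | step 6 | trans bromo acetate of F3 with bromine at oxolane C3 (cis to the ring substituents) and acetoxy at C4 | COc1ccc(COC[C@@H]2O[C@H](c3ccccc3)[C@@H](OC(C)=O)[C@@H]2Br)cc1
F6 | step 6 | regioisomeric trans bromo acetate with acetoxy at oxolane C3 and bromine at C4 | COc1ccc(COC[C@@H]2O[C@H](c3ccccc3)[C@H](Br)[C@H]2OC(C)=O)cc1
F7 | step 9 | (1S,2S,4R,5R)-2-(2,2-dibromoethenyl)-4-phenyl-3,6-dioxabicyclo[3.1.0]hexane | BrC(Br)=C[C@@H]1O[C@H](c2ccccc2)[C@H]2O[C@@H]12
F8 | step 9 | tert-butyl 3-[(1S,2S,4R,5R)-4-phenyl-3,6-dioxabicyclo[3.1.0]hexan-2-yl]prop-2-ynoate | CC(C)(C)OC(=O)C#C[C@@H]1O[C@H](c2ccccc2)[C@H]2O[C@@H]12
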